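**Retrosynthetic overview** (target numbering: C1 ketone carbon, C2 carbon bearing CH2OH, C3 vinyl CH, C4 propanoate carbinol, C5 isopropyl carbon, C6 enoate carbinol)

1. 24 ⇐ desilylation ⇐ Stille hydroxymethylation at C2 ⇐ C4 propanoylation ⇐ 2-bromo-6-acyloxycyclohex-2-enone 19.
2. 19 ⇐ key ring enlargement of the 6,6-dibromobicyclo[3.1.0]hexane 16: Ag(I)-triggered electrocyclic cyclopropane opening turns the cyclopentane (C1, C3, C4, C5, C6) into the cyclohexene, the CBr2 carbon becoming C2; the allyl cation is caught by the C6 ester and released oxidatively (Kornblum) as the C1 ketone.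
3. Enabling feature: the one-carbon CBr2 bridge of the fused cyclopropane spans C1 and C3 of the five-membered ring, so its endo C–Br bond ionises as the C1–C3 bond opens; the ester C=O on the adjacent ring carbon C6 can close a 1,3-dioxolan-2-ylium ring onto C1 only, because the C4 oxygen carries a non-participating silyl group.
4. 16 ⇐ esterification with acid 15 ⇐ CBr2 addition to the differentiated trans-diol 8 ⇐ hydroxyl-directed reduction of (4S,5R)-4-hydroxy-5-isopropylcyclopent-2-enone 5 ⇐ lipase resolution ⇐ Piancatelli rearrangement of furylcarbinol 3 (furfural + i-PrMgCl).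
5. Ring order: furan (dearomatised) → cyclopentenone → bicyclo[3.1.0]hexane → cyclohexenone; the side-chain acid 15 comes from a Wittig olefination.

Key step: step 13

Assumption: in the lipase resolution (step 3) the (4R,5S)-enantiomer is the one acylated faster (empirical size rule for lipases, CH(iPr)C=O side as the large group); should the enzyme prefer the other enantiomer, the acetate fraction would be carried on after lipase-mediated methanolysis.

Remark: the enoate side chain is attached only after the dibromocarbene step, because a trisubstituted enoate would compete with the deactivated ring alkene for the carbene.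

**Route**

Step 1
Reactants: 1 furfural; 2 isopropylmagnesium chloride
Product: 3 1-(furan-2-yl)-2-methylpropan-1-ol (racemic)
Conditions: THF, 0 °C; aq. NH4Cl
Reagents that add atoms: none
Why: Grignard 1,2-addition to the aldehyde; the carbinol centre may be racemic because it is flattened in step 2.

Step 2
Reactants: 3 1-(furan-2-yl)-2-methylpropan-1-ol
Product: 4 rac-trans-4-hydroxy-5-(propan-2-yl)cyclopent-2-en-1-one
Conditions: ZnCl2, dioxane–H2O, reflux, pH ca. 5–6
Reagents that add atoms: water, O
Why: Piancatelli rearrangement (ionisation of the furylcarbinol, water attack at C5 of the furan, ring opening to a hydroxypentadienyl cation, conrotatory 4π electrocyclisation), which should give only the trans 4-hydroxy/5-isopropyl relation.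

Step 3
Reactants: 4 rac-trans-4-hydroxy-5-(propan-2-yl)cyclopent-2-en-1-one
Product: 5 (4S,5R)-4-hydroxy-5-(propan-2-yl)cyclopent-2-en-1-one (recovered, non-acylated enantiomer)
Conditions: immobilised lipase PS, vinyl acetate, MTBE, 30 °C, stopped near half conversion; chromatography
Reagents that add atoms: none
Why: lipase-catalysed kinetic resolution by enantioselective transesterification, a standard way to enantiopure 4-hydroxycyclopentenones; the acetate of the other enantiomer is separated.

Step 4
Reactants: 5 (4S,5R)-4-hydroxy-5-(propan-2-yl)cyclopent-2-en-1-one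
Product: 6 (1S,3S)-2-(propan-2-yl)cyclopent-4-ene-1,3-diol (trans-diol, one OH cis and one trans to isopropyl)
Conditions: Me4NBH(OAc)3, MeCN–AcOH, −30 to −20 °C; aq. Rochelle salt
Reagents that add atoms: none
Why: hydroxyl-directed Evans–Saksena reduction: the alkoxyborohydride on the existing hydroxyl delivers hydride to the ketone face on which that hydroxyl sits, which is also the face anti to isopropyl, so the new carbinol (target C4) should be anti to the old one and cis to isopropyl.

Step 5
Reactants: 6 (1S,3S)-2-(propan-2-yl)cyclopent-4-ene-1,3-diol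
Product: 7 mono-pivalate of 6 at the hydroxyl trans to isopropyl (4-hydroxy-5-(propan-2-yl)cyclopent-2-en-1-yl 2,2-dimethylpropanoate, free OH cis to isopropyl)
Conditions: PivCl (1.05 equiv), pyridine, CH2Cl2, −30 to 0 °C
Reagents that add atoms: pivaloyl chloride, CC(C)(C)C(=O)Cl
Why: steric differentiation of a diol by a bulky acyl chloride: the hydroxyl trans to the vicinal isopropyl group is much less hindered than the cis one and should react first.

Step 6
Reactants: 7 mono-pivalate
Product: 8 TBS ether of 7 (OPiv trans and OTBS cis to isopropyl)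
Conditions: TBSOTf, 2,6-lutidine, CH2Cl2, −78 to 0 °C
Reagents that add atoms: tert-butyldimethylsilyl trifluoromethanesulfonate, CC(C)(C)[Si](C)(C)OS(=O)(=O)C(F)(F)F
Why: silyl triflate silylation of the hindered hydroxyl; a silyl ether is chosen because it cannot act as a neighbouring group in step 13.

Step 7
Reactants: 8 pivalate TBS ether
Product: 9 6,6-dibromobicyclo[3.1.0]hexane with OPiv (trans to isopropyl) and OTBS (cis to isopropyl) on the carbons next to the bridgeheads, CBr2 bridge drawn on the face of the OPiv group
Conditions: CHBr3, 50% aq. NaOH, BnEt3NCl (cat.), CH2Cl2, 0 °C to rt, excess reagent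
Reagents that add atoms: bromoform, BrC(Br)Br
Why: phase-transfer dibromocarbene [2+1] cycloaddition to the cis ring alkene; pivalate and TBS ether withstand the base, and since both cyclopropane faces lead to the same cation in step 13 the facial selectivity (expected anti to OTBS and isopropyl) is of no consequence.

Step 8
Reactants: 9 dibromocyclopropane pivalate
Product: 10 the corresponding alcohol (hydroxyl trans to isopropyl, OTBS cis to isopropyl)
Conditions: DIBAL-H, CH2Cl2, −78 °C; aq. Rochelle salt
Reagents that add atoms: none
Why: reductive cleavage of the pivalate by DIBAL-H at low temperature, which leaves the C–Br bonds and the silyl ether alone.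

Step 9
Reactants: 11 glycolaldehyde dimer (1,4-dioxane-2,5-diol); 12 ethyl 2-(triphenylphosphoranylidene)propanoate
Product: 13 ethyl (2E)-4-hydroxy-2-methylbut-2-enoate
Conditions: CH2Cl2, reflux
Reagents that add atoms: none
Why: Wittig olefination of glycolaldehyde (released from its dimer) with the stabilised α-methyl ylide, which should give the (E)-trisubstituted enoate (ester trans to CH2OH).

Step 10
Reactants: 13 ethyl (2E)-4-hydroxy-2-methylbut-2-enoate
Product: 14 ethyl (2E)-4-[(tert-butyldiphenylsilyl)oxy]-2-methylbut-2-enoate
Conditions: TBDPSCl, imidazole, DMF, rt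
Reagents that add atoms: tert-butyl(chloro)diphenylsilane, CC(C)(C)[Si](Cl)(c1ccccc1)c1ccccc1
Why: silylation of the primary allylic alcohol; TBDPS is chosen because it outlasts the acidic TBS removal of step 14.

Step 11
Reactants: 14 silylated ethyl ester
Product: 15 (2E)-4-[(tert-butyldiphenylsilyl)oxy]-2-methylbut-2-enoic acid
Conditions: LiOH, THF–MeOH–H2O, rt; then dilute HCl to pH 3–4
Reagents that add atoms: lithium hydroxide, [Li+].[OH-]
Why: saponification of the ethyl ester; silyl ether and alkene geometry are stable to LiOH.

Step 12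
Reactants: 10 dibromocyclopropyl alcohol; 15 side-chain acid
Product: 16 ester of 10 with 15 (enoate trans to isopropyl, OTBS cis to isopropyl, CBr2 bridge intact)
Conditions: EDC·HCl, DMAP, CH2Cl2, 0 °C to rt
Reagents that add atoms: none
Why: Steglich esterification of the secondary alcohol; the carbinol configuration is untouched.

Step 13
Reactants: 16 dibromocyclopropane enoate
Product: 19 2-bromo-4-[(tert-butyldimethylsilyl)oxy]-5-(propan-2-yl)-6-{[(2E)-4-(tert-butyldiphenylsilyloxy)-2-methylbut-2-enoyl]oxy}cyclohex-2-en-1-one (configuration at C4/C5/C6 as in the target), via acyloxonium tetrafluoroborate 17 (not isolated), via alkoxysulfonium tetrafluoroborate 18 (not isolated)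
Conditions: AgBF4, CH2Cl2, −40 to 0 °C, dark; then DMSO (10 equiv), 0 °C to rt; then Et3N, 0 °C
Reagents that add atoms: dimethyl sulfoxide, CS(C)=O
Why: Proposed new method: Ag(I) removes the endo bromide while the C1–C3 bond shared by cyclopropane and cyclopentane opens in a thermally allowed disrotatory 2π-electrocyclic process, so the five-membered ring becomes a 2-bromocyclohex-2-enyl cation with the former CBr2 carbon as C2; the carbonyl oxygen of the C6 ester then closes onto the adjacent terminus C1 (five-membered, cis-fused 1,3-dioxolan-2-ylium ion 17), DMSO opens this ion by SN2 attack at the allylic carbon C1 to give alkoxysulfonium salt 18 with the ester restored, and Et3N collapses 18 to the ketone as in a Kornblum oxidation. The closest known reaction types are the silver-promoted ring opening of ring-fused gem-dibromocyclopropanes with capture of the allyl cation by oxygen nucleophiles, neighbouring-group participation by vicinal esters, and the AgBF4/DMSO/Et3N oxidation of halides; their merger in one flask is the new element. No ring is closed permanently: the six-membered ring arises by ring opening, and the temporary dioxolanylium ring (5-exo-type O-attack) is opened again. No new stereocentre remains because C1 ends sp2; C4, C5 and C6 are untouched, and the C6 ester, now α to the ketone, already sits in the thermodynamically preferred trans relation to isopropyl. The step needs oxygenation at the allyl terminus next to C6 and not at the one next to C4; this is secured because only the C6 ester can bridge (C4 carries OTBS), attack at the allylic sp3 carbon avoids the acyl scrambling that hydrolysis would cause, and the remaining vinylic bromine stays on C2 as the handle for step 16.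

Step 14
Reactants: 19 bromoenone silyl ether
Product: 20 the C4 alcohol (2-bromo-4-hydroxy-5-isopropyl-6-acyloxycyclohex-2-en-1-one, OH cis to isopropyl)
Conditions: CSA (cat.), MeOH–CH2Cl2, 0 °C to rt
Reagents that add atoms: none
Why: acid-catalysed methanolysis should remove the secondary TBS ether while the primary TBDPS ether, far more stable to acid, stays.

Step 15
Reactants: 20 C4 alcohol
Product: 21 the C4 propanoate (2-bromo-5-isopropyl-4-(propanoyloxy)-6-acyloxycyclohex-2-en-1-one)
Conditions: (EtCO)2O, pyridine, DMAP (cat.), CH2Cl2, 0 °C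
Reagents that add atoms: propanoic anhydride, CCC(=O)OC(=O)CC
Why: acylation of the hydroxyl with retention, which fixes the propanoate cis to isopropyl.

Step 16
Reactants: 21 bromoenone diester; 22 (tributylstannyl)methanol
Product: 23 2-(hydroxymethyl) enone with the side-chain TBDPS ether still in place
Conditions: Pd2(dba)3 (cat.), AsPh3, CuI, NMP, 45 °C
Reagents that add atoms: none
Why: Stille coupling of the α-bromoenone with the hydroxymethylstannane; oxidative addition into the activated C2–Br bond should outrun ionisation of the hindered allylic propanoate under these ligand-poor conditions.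

Step 17
Reactants: 23 silyl-protected target
Product: 24 CNP0285949.1, (1R,5S,6S)-3-(hydroxymethyl)-2-oxo-6-(propan-2-yl)-5-(propanoyloxy)cyclohex-3-en-1-yl (2E)-4-hydroxy-2-methylbut-2-enoate
Conditions: HF·pyridine, pyridine, THF, 0 °C to rt
Reagents that add atoms: none
Why: fluoride cleavage of the primary TBDPS ether under buffered, non-basic conditions that should spare the two esters, the α-acyloxy ketone and the γ-acyloxy enone.

**Compound list**

1 | furfural | O=Cc1ccco1 | starting material
2 | isopropylmagnesium chloride | CC(C)[Mg]Cl | starting material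
3 | 1-(furan-2-yl)-2-methylpropan-1-ol (racemic) | CC(C)C(O)c1ccco1 | intermediate
4 | rac-trans-4-hydroxy-5-(propan-2-yl)cyclopent-2-en-1-one (racemate; one enantiomer drawn) | O=C1C=C[C@H](O)[C@H]1C(C)C | intermediate
5 | (4S,5R)-4-hydroxy-5-(propan-2-yl)cyclopent-2-en-1-one | O=C1C=C[C@H](O)[C@H]1C(C)C | intermediate
6 | (1S,3S)-2-(propan-2-yl)cyclopent-4-ene-1,3-diol | O[C@H]1C=C[C@H](O)C1C(C)C | intermediate
7 | mono-pivalate of 6 (OPiv trans, OH cis to isopropyl) | O[C@H]1C=C[C@H](OC(=O)C(C)(C)C)[C@H]1C(C)C | intermediate
8 | TBS ether of 7 | CC(C)(C)[Si](C)(C)O[C@H]1C=C[C@H](OC(=O)C(C)(C)C)[C@H]1C(C)C | intermediate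
9 | 6,6-dibromobicyclo[3.1.0]hexane pivalate TBS ether (CBr2 on the OPiv face) | CC(C)(C)[Si](C)(C)O[C@H]1[C@@H]2C(Br)(Br)[C@@H]2[C@H](OC(=O)C(C)(C)C)[C@H]1C(C)C | intermediate
10 | dibromocyclopropyl alcohol (OH trans, OTBS cis to isopropyl) | CC(C)(C)[Si](C)(C)O[C@H]1[C@@H]2C(Br)(Br)[C@@H]2[C@H](O)[C@H]1C(C)C | intermediate
11 | glycolaldehyde dimer (1,4-dioxane-2,5-diol) | OC1COC(O)CO1 | starting material
12 | ethyl 2-(triphenylphosphoranylidene)propanoate | CCOC(=O)C(C)=P(c1ccccc1)(c1ccccc1)c1ccccc1 | starting material
13 | ethyl (2E)-4-hydroxy-2-methylbut-2-enoate | CCOC(=O)/C(C)=C/CO | intermediate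
14 | ethyl (2E)-4-[(tert-butyldiphenylsilyl)oxy]-2-methylbut-2-enoate | CCOC(=O)/C(C)=C/CO[Si](c1ccccc1)(c1ccccc1)C(C)(C)C | intermediate
15 | (2E)-4-[(tert-butyldiphenylsilyl)oxy]-2-methylbut-2-enoic acid | OC(=O)/C(C)=C/CO[Si](c1ccccc1)(c1ccccc1)C(C)(C)C | intermediate
16 | ester of 10 with 15 | CC(C)(C)[Si](C)(C)O[C@H]1[C@@H]2C(Br)(Br)[C@@H]2[C@H](OC(=O)/C(C)=C/CO[Si](c3ccccc3)(c3ccccc3)C(C)(C)C)[C@H]1C(C)C | intermediate
17 | cis-fused 1,3-dioxolan-2-ylium tetrafluoroborate on C1/C6 of the 2-bromocyclohexene | CC(C)(C)[Si](C)(C)O[C@H]1C=C(Br)[C@@H]2O[C+](/C(C)=C/CO[Si](c3ccccc3)(c3ccccc3)C(C)(C)C)O[C@@H]2[C@H]1C(C)C.F[B-](F)(F)F | intermediate (not isolated)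
18 | C1 alkoxydimethylsulfonium tetrafluoroborate (C1–O trans to the C6 ester) | CC(C)(C)[Si](C)(C)O[C@H]1C=C(Br)[C@@H](O[S+](C)C)[C@H](OC(=O)/C(C)=C/CO[Si](c2ccccc2)(c2ccccc2)C(C)(C)C)[C@H]1C(C)C.F[B-](F)(F)F | intermediate (not isolated)
19 | 2-bromo-4-OTBS-5-isopropyl-6-acyloxycyclohex-2-en-1-one | CC(C)(C)[Si](C)(C)O[C@H]1C=C(Br)C(=O)[C@H](OC(=O)/C(C)=C/CO[Si](c2ccccc2)(c2ccccc2)C(C)(C)C)[C@H]1C(C)C | intermediate
20 | 2-bromo-4-hydroxy-5-isopropyl-6-acyloxycyclohex-2-en-1-one | O[C@H]1C=C(Br)C(=O)[C@H](OC(=O)/C(C)=C/CO[Si](c2ccccc2)(c2ccccc2)C(C)(C)C)[C@H]1C(C)C | intermediate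
21 | 2-bromo-5-isopropyl-4-(propanoyloxy)-6-acyloxycyclohex-2-en-1-one | CCC(=O)O[C@H]1C=C(Br)C(=O)[C@H](OC(=O)/C(C)=C/CO[Si](c2ccccc2)(c2ccccc2)C(C)(C)C)[C@H]1C(C)C | intermediate
22 | (tributylstannyl)methanol | CCCC[Sn](CCCC)(CCCC)CO | starting material
23 | TBDPS ether of the target at the side-chain hydroxyl | CCC(=O)O[C@H]1C=C(CO)C(=O)[C@H](OC(=O)/C(C)=C/CO[Si](c2ccccc2)(c2ccccc2)C(C)(C)C)[C@H]1C(C)C | intermediate
24 | CNP0285949.1 | CCC(=O)O[C@H]1C=C(CO)C(=O)[C@H](OC(=O)/C(C)=C/CO)[C@H]1C(C)C | target

**Count and risks**

Total step count: 17. Longest linear sequence: 14 steps (steps 1–8 and 12–17); the side-chain branch (steps 9–11) joins at step 12.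

Steps most likely to fail:

1. Step 13 (Proposed new method). The cation or the acyloxonium ion may be attacked at the wrong position (DMSO at the acyloxonium carbon or at C3), adventitious water may hydrolyse the acyloxonium ion with acyl scrambling, or acid traces may desilylate. The fallback uses known chemistry and shifts regiocontrol to a temporary ring. It sets out from alcohol 10, which with Boc2O/DMAP should give the tert-butyl carbonate of 10 F1. AgBF4 in CH2Cl2 should open the cyclopropane, the carbonate oxygen being the only nucleophile able to reach C1, and loss of isobutene should give the cis-fused C1/C6 cyclic carbonate F2. K2CO3 in MeOH should give the cis-1,6-diol F3, and MnO2 should oxidise only the allylic C1 hydroxyl to the 6-hydroxy-2-bromoenone F4. EDC/DMAP esterification of F4 with acid 15 comes back to the route at 19.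

2. Step 5. Discrimination between the two hydroxyls may be incomplete (acylation at the hindered oxygen, bis-acylation). The fallback differentiates by order of events instead of by sterics. It sets out from hydroxy enone 5, whose single hydroxyl is pivaloylated (PivCl, pyridine) to the 4-pivaloyloxy enone F5. Reagent-controlled CBS reduction of the ketone (Me-CBS of the required handedness, catecholborane, hydride anti to isopropyl) then comes back to the route at 7.

3. Step 16. Transmetalation of the sp3 stannane may be slow, and on heating Pd(0) may ionise the allylic propanoate, leading to elimination and aromatisation. The fallback replaces the Pd/Sn coupling by a Nozaki–Hiyama–Kishi coupling: it sets out from 21, and CrCl2, NiCl2 (cat.) and paraformaldehyde in DMF at rt should add the alkenylchromium species to formaldehyde, coming back to the route at 23 without any new compound (F0).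

Further compounds
F1 | step 13 | tert-butyl carbonate of 10 | CC(C)(C)[Si](C)(C)O[C@H]1[C@@H]2C(Br)(Br)[C@@H]2[C@H](OC(=O)OC(C)(C)C)[C@H]1C(C)C
F2 | step 13 | cis-fused C1/C6 cyclic carbonate of 2-bromo-4-OTBS-5-isopropylcyclohex-2-ene-1,6-diol | CC(C)(C)[Si](C)(C)O[C@H]1C=C(Br)[C@@H]2OC(=O)O[C@@H]2[C@H]1C(C)C
F3 | step 13 | 2-bromo-4-OTBS-5-isopropylcyclohex-2-ene-1,6-diol (cis-diol) | CC(C)(C)[Si](C)(C)O[C@H]1C=C(Br)[C@H](O)[C@H](O)[C@H]1C(C)C
F4 | step 13 | 2-bromo-6-hydroxy-4-OTBS-5-isopropylcyclohex-2-en-1-one | CC(C)(C)[Si](C)(C)O[C@H]1C=C(Br)C(=O)[C@H](O)[C@H]1C(C)C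
F5 | step 5 | (4S,5R)-4-(pivaloyloxy)-5-isopropylcyclopent-2-en-1-one | O=C1C=C[C@H](OC(=O)C(C)(C)C)[C@H]1C(C)C
F0 | step 16 | none | none
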